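Everything rests on opening flavonol ring C of the target at O1–C2 and at the C3–OH bond, which leads back to a 2'-hydroxychalcone that already carries the finished 5-hydroxy-7-methoxyflavone on its C5' carbon. Because ring A of the flavonol has hydrogen at C5 (no C6' substituent in the chalcone), alkaline peroxide should close ring C (O1, C2, C3, C4) through the six-membered pathway and install the C3 hydroxyl in the same operation. The precursor, chalcone 12, is assembled by Suzuki coupling of a 3'-bromoflavone with a borylated 4-O-benzylresacetophenone followed by aldol condensation with anisaldehyde; the C7 benzyl ether is removed last.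

Key step: step 9

Remark: the biaryl axis has only one ortho oxygen substituent on each ring and is taken to rotate freely, so the target has no stereogenic element. The only stereo-descriptors in the route are the (E)-alkene of 12 and the transient trans centres of 13.

**Step 1**
Reactants: 1 3-bromo-4-methoxybenzoic acid
Product: 2 3-bromo-4-methoxybenzoyl chloride
Conditions: SOCl2, cat. DMF, toluene, 80 °C; evaporate
Reagents that add atoms: thionyl chloride, O=S(Cl)Cl
Why: Standard acyl chloride formation from an aryl carboxylic acid through the chlorosulfite, with the aryl bromide and the methyl ether inert.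

**Step 2**
Reactants: 3 2',6'-dihydroxy-4'-methoxyacetophenone; 2 3-bromo-4-methoxybenzoyl chloride
Product: 4 1-(3-bromo-4-methoxyphenyl)-3-(2,6-dihydroxy-4-methoxyphenyl)propane-1,3-dione
Conditions: 3, LiN(SiMe3)2 (4 equiv.), THF, −78 → −10 °C; then 2, −78 °C → rt; aq. HCl
Reagents that add atoms: none
Why: The lithium enolate of the bis-phenoxide should be C-aroylated by the acid chloride (crossed Claisen acylation, the one-flask form of the Baker–Venkataraman sequence), and any O-aroyl ester formed should undergo the Baker–Venkataraman O-to-C acyl shift under the excess base to the same 1,3-diketone.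

**Step 3**
Reactants: 4 1-(3-bromo-4-methoxyphenyl)-3-(2,6-dihydroxy-4-methoxyphenyl)propane-1,3-dione
Product: 5 2-(3-bromo-4-methoxyphenyl)-5-hydroxy-7-methoxy-4H-chromen-4-one (3'-bromo-5-hydroxy-7,4'-dimethoxyflavone)
Conditions: cat. H2SO4, AcOH, 100 °C
Reagents that add atoms: none
Why: Acid-catalysed cyclodehydration of the o-hydroxyaryl 1,3-diketone (closing stage of the Baker–Venkataraman flavone synthesis); the two phenols are equivalent by symmetry, so a single flavone should form, with the remaining hydroxyl at C5.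

**Step 4**
Reactants: 6 2,4-dihydroxyacetophenone
Product: 7 1-(4-benzyloxy-2-hydroxyphenyl)ethan-1-one
Conditions: BnBr (1.05 equiv.), K2CO3, acetone, reflux
Reagents that add atoms: benzyl bromide, BrCc1ccccc1
Why: Williamson etherification that should be selective for the C4 hydroxyl, because the C2 hydroxyl is hydrogen-bonded to the acetyl carbonyl and is much less nucleophilic.

**Step 5**
Reactants: 7 1-(4-benzyloxy-2-hydroxyphenyl)ethan-1-one
Product: 8 1-(4-benzyloxy-5-bromo-2-hydroxyphenyl)ethan-1-one
Conditions: NBS (1.0 equiv.), MeCN, 0 °C → rt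
Reagents that add atoms: N-bromosuccinimide, O=C1CCC(=O)N1Br
Why: Electrophilic aromatic bromination should go to C5, which is para to the hydroxyl and ortho to the benzyloxy group and less hindered than C3 between the two oxygens.

**Step 6**
Reactants: 8 1-(4-benzyloxy-5-bromo-2-hydroxyphenyl)ethan-1-one
Product: 9 1-[4-benzyloxy-2-hydroxy-5-(4,4,5,5-tetramethyl-1,3,2-dioxaborolan-2-yl)phenyl]ethan-1-one
Conditions: B2pin2, Pd(dppf)Cl2 (5 mol %), KOAc, 1,4-dioxane, 90 °C
Reagents that add atoms: bis(pinacolato)diboron, CC1(C)OB(OC1(C)C)B1OC(C)(C)C(C)(C)O1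
Why: Miyaura borylation of an aryl bromide; the weak acetate base should leave the chelated phenol and the methyl ketone untouched and should not promote coupling of the product boronate.

**Step 7**
Reactants: 5 2-(3-bromo-4-methoxyphenyl)-5-hydroxy-7-methoxy-4H-chromen-4-one; 9 1-[4-benzyloxy-2-hydroxy-5-(4,4,5,5-tetramethyl-1,3,2-dioxaborolan-2-yl)phenyl]ethan-1-one
Product: 10 2-[3-(5-acetyl-2-benzyloxy-4-hydroxyphenyl)-4-methoxyphenyl]-5-hydroxy-7-methoxy-4H-chromen-4-one
Conditions: Pd(OAc)2 (5 mol %), SPhos (10 mol %), K3PO4, 1,4-dioxane/H2O, 90 °C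
Reagents that add atoms: none
Why: Suzuki–Miyaura cross-coupling (oxidative addition of the aryl bromide to zerovalent palladium, phosphate-assisted transmetalation of the boronate, reductive elimination); the bulky electron-rich SPhos ligand is chosen because each partner has one ortho oxygen substituent, and the chelated phenols, the ketone and the benzyl ether should be tolerated.

**Step 8**
Reactants: 10 2-[3-(5-acetyl-2-benzyloxy-4-hydroxyphenyl)-4-methoxyphenyl]-5-hydroxy-7-methoxy-4H-chromen-4-one; 11 4-methoxybenzaldehyde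
Product: 12 (E)-1-{4-benzyloxy-2-hydroxy-5-[5-(5-hydroxy-7-methoxy-4-oxo-4H-chromen-2-yl)-2-methoxyphenyl]phenyl}-3-(4-methoxyphenyl)prop-2-en-1-one
Conditions: KOH (50% aq.), EtOH/THF, 0 °C → rt; aq. HCl
Reagents that add atoms: none
Why: Claisen–Schmidt condensation in which the methyl ketone enolate adds to the non-enolisable aldehyde and E1cB dehydration gives the conjugated (E)-enone under thermodynamic control, while the flavone, held as its C5 phenoxide, should be too poor an acceptor to be opened by hydroxide at room temperature.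

**Step 9**
Reactants: 12 (E)-1-{4-benzyloxy-2-hydroxy-5-[5-(5-hydroxy-7-methoxy-4-oxo-4H-chromen-2-yl)-2-methoxyphenyl]phenyl}-3-(4-methoxyphenyl)prop-2-en-1-one
Product: 14 7-benzyloxy-3-hydroxy-6-[5-(5-hydroxy-7-methoxy-4-oxo-4H-chromen-2-yl)-2-methoxyphenyl]-2-(4-methoxyphenyl)-4H-chromen-4-one, via trans-dihydroflavonol 13 (not isolated)
Conditions: 30% aq. H2O2, 2 M aq. NaOH, MeOH/THF, 0 °C → rt; aq. HCl
Reagents that add atoms: hydrogen peroxide, OO
Why: Hydroxide ionises the C2' phenol, whose oxygen adds to the enone β-carbon in a 6-endo-trig oxa-Michael closure that forms O1–C2 and ring C, and the resulting flavanone enolate is hydroxylated at C3 by hydrogen peroxide (C3–O bond) to give dihydroflavonol 13, which is dehydrogenated to the flavonol in the same alkaline peroxide medium. The closest known reaction is the Algar–Flynn–Oyamada oxidation of 2'-hydroxychalcones that have hydrogen at C6'. The two sp3 centres at C2 and C3 of 13 arise as the racemic, thermodynamically preferred trans pair and are erased by the dehydrogenation, so no stereocentre has to be controlled. The selectivity required is six-membered flavonol closure over five-membered aurone formation through attack at the α-carbon; it should be secured by the hydrogen at C6' (C5 of ring A), the substitution pattern for which this oxidation is known to give flavonols, and by the benzyl ether at C4', which prevents a second phenoxide from deactivating the enone. The finished flavone should pass through unchanged, because its C5 hydroxyl is ionised or chelated to the C4 carbonyl, which lowers the electrophilicity of its C2 towards hydroperoxide at 0–25 °C.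

**Step 10**
Reactants: 14 7-O-benzyl derivative of the target
Product: 15 3,7-dihydroxy-6-[5-(5-hydroxy-7-methoxy-4-oxo-4H-chromen-2-yl)-2-methoxyphenyl]-2-(4-methoxyphenyl)-4H-chromen-4-one
Conditions: H2 (1 atm), 10% Pd/C, THF/MeOH, rt
Reagents that add atoms: none
Why: Catalytic hydrogenolysis of the aryl benzyl ether, which at 1 atm should be much faster than reduction of the conjugated C2=C3 bonds of the flavone and flavonol, so the reaction is stopped after one equivalent of hydrogen is taken up.

**Compound list**

1 | 3-bromo-4-methoxybenzoic acid | COc1ccc(C(=O)O)cc1Br | starting material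
2 | 3-bromo-4-methoxybenzoyl chloride | COc1ccc(C(Cl)=O)cc1Br | intermediate
3 | 2',6'-dihydroxy-4'-methoxyacetophenone | CC(=O)c1c(O)cc(OC)cc1O | starting material
4 | 1-(3-bromo-4-methoxyphenyl)-3-(2,6-dihydroxy-4-methoxyphenyl)propane-1,3-dione (drawn as the diketo tautomer) | COc1cc(O)c(C(=O)CC(=O)c2ccc(OC)c(Br)c2)c(O)c1 | intermediate
5 | 2-(3-bromo-4-methoxyphenyl)-5-hydroxy-7-methoxy-4H-chromen-4-one | COc1cc(O)c2c(=O)cc(-c3ccc(OC)c(Br)c3)oc2c1 | intermediate
6 | 2,4-dihydroxyacetophenone | CC(=O)c1ccc(O)cc1O | starting material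
7 | 1-(4-benzyloxy-2-hydroxyphenyl)ethan-1-one | CC(=O)c1ccc(OCc2ccccc2)cc1O | intermediate
8 | 1-(4-benzyloxy-5-bromo-2-hydroxyphenyl)ethan-1-one | CC(=O)c1cc(Br)c(OCc2ccccc2)cc1O | intermediate
9 | 1-[4-benzyloxy-2-hydroxy-5-(4,4,5,5-tetramethyl-1,3,2-dioxaborolan-2-yl)phenyl]ethan-1-one | CC(=O)c1cc(B2OC(C)(C)C(C)(C)O2)c(OCc2ccccc2)cc1O | intermediate
10 | 2-[3-(5-acetyl-2-benzyloxy-4-hydroxyphenyl)-4-methoxyphenyl]-5-hydroxy-7-methoxy-4H-chromen-4-one | CC(=O)c1cc(-c2cc(-c3cc(=O)c4c(O)cc(OC)cc4o3)ccc2OC)c(OCc2ccccc2)cc1O | intermediate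
11 | 4-methoxybenzaldehyde | COc1ccc(C=O)cc1 | starting material
12 | (E)-1-{4-benzyloxy-2-hydroxy-5-[5-(5-hydroxy-7-methoxy-4-oxo-4H-chromen-2-yl)-2-methoxyphenyl]phenyl}-3-(4-methoxyphenyl)prop-2-en-1-one | COc1ccc(/C=C/C(=O)c2cc(-c3cc(-c4cc(=O)c5c(O)cc(OC)cc5o4)ccc3OC)c(OCc3ccccc3)cc2O)cc1 | intermediate
13 | racemic trans-7-benzyloxy-3-hydroxy-6-[5-(5-hydroxy-7-methoxy-4-oxo-4H-chromen-2-yl)-2-methoxyphenyl]-2-(4-methoxyphenyl)chroman-4-one (dihydroflavonol; the 2R,3R enantiomer is drawn) | COc1ccc([C@@H]2[C@@H](O)C(=O)c3cc(-c4cc(-c5cc(=O)c6c(O)cc(OC)cc6o5)ccc4OC)c(OCc4ccccc4)cc3O2)cc1 | intermediate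
14 | 7-benzyloxy-3-hydroxy-6-[5-(5-hydroxy-7-methoxy-4-oxo-4H-chromen-2-yl)-2-methoxyphenyl]-2-(4-methoxyphenyl)-4H-chromen-4-one | COc1ccc(-c2oc3cc(OCc4ccccc4)c(-c4cc(-c5cc(=O)c6c(O)cc(OC)cc6o5)ccc4OC)cc3c(=O)c2O)cc1 | intermediate
15 | 3,7-dihydroxy-6-[5-(5-hydroxy-7-methoxy-4-oxo-4H-chromen-2-yl)-2-methoxyphenyl]-2-(4-methoxyphenyl)-4H-chromen-4-one | COc1ccc(-c2oc3cc(O)c(-c4cc(-c5cc(=O)c6c(O)cc(OC)cc6o5)ccc4OC)cc3c(=O)c2O)cc1 | target

**Step count**

Total steps: 10.
Longest linear sequence: 7 steps (steps 1, 2, 3, 7, 8, 9, 10, or equally steps 4, 5, 6, 7, 8, 9, 10).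

**Steps most likely to fail**

1. Step 9. Closure at the α-carbon to the five-membered aurone may compete, the oxidation may stop at the dihydroflavonol stage, or the flavonol may be degraded by alkaline peroxide. The fallback sets out from 12 and comes back at 14, and separates ring closure from C3 oxygenation. Chalcone 12 would be isomerised with NaOAc in refluxing EtOH to the racemic flavanone F1. Nitrosation at C3 with isoamyl nitrite and HCl in EtOH/THF should give the 3-hydroxyimino flavanone F2. Hydrolysis of the oxime with aq. HCl in AcOH would release the flavan-3,4-dione, whose enol tautomer is flavonol 14 (Kostanecki flavonol synthesis).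

2. Step 7. Protodeboronation of the electron-rich boronate 9 may outrun transmetalation, or coupling may be slow at a biaryl bond flanked by two ortho oxygen substituents. The fallback sets out from 5 and 8 and comes back at 10, and reverses the polarity of the coupling. Bromoflavone 5 would be borylated (B2pin2, Pd(dppf)Cl2, KOAc, 1,4-dioxane, 90 °C) to the flavone 3'-pinacol boronate F3, whose boron sits on a less electron-rich ring. F3 would then be coupled with aryl bromide 8 (Pd(OAc)2, SPhos, K3PO4, 1,4-dioxane/H2O) to give 10, and step 6 would be dropped.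

3. Step 8. During the long exposure to concentrated KOH, hydroxide may add to C2 of the flavone and open its ring C, or the condensation may stall because the poly-anion precipitates. The fallback sets out from 8 and comes back at 12, and moves the aldol ahead of the biaryl coupling so that the flavone never meets concentrated hydroxide. Bromide 8 would be condensed with 11 (KOH, EtOH, rt) to the bromochalcone F4. F4 would then be joined to the flavone 3'-pinacol boronate F3 (made from 5 as in the fallback to step 7) by Suzuki–Miyaura coupling under weakly basic conditions (Pd(OAc)2, SPhos, K3PO4, 1,4-dioxane/H2O) to give 12 directly.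

**Further compounds**

F1 | step 9 | racemic 7-benzyloxy-6-[5-(5-hydroxy-7-methoxy-4-oxo-4H-chromen-2-yl)-2-methoxyphenyl]-2-(4-methoxyphenyl)chroman-4-one | COc1ccc(C2CC(=O)c3cc(-c4cc(-c5cc(=O)c6c(O)cc(OC)cc6o5)ccc4OC)c(OCc4ccccc4)cc3O2)cc1
F2 | step 9 | racemic 7-benzyloxy-3-(hydroxyimino)-6-[5-(5-hydroxy-7-methoxy-4-oxo-4H-chromen-2-yl)-2-methoxyphenyl]-2-(4-methoxyphenyl)chroman-4-one | COc1ccc(C2Oc3cc(OCc4ccccc4)c(-c4cc(-c5cc(=O)c6c(O)cc(OC)cc6o5)ccc4OC)cc3C(=O)C2=NO)cc1
F3 | step 7 | 5-hydroxy-7-methoxy-2-[4-methoxy-3-(4,4,5,5-tetramethyl-1,3,2-dioxaborolan-2-yl)phenyl]-4H-chromen-4-one | COc1cc(O)c2c(=O)cc(-c3ccc(OC)c(B4OC(C)(C)C(C)(C)O4)c3)oc2c1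
F4 | step 8 | (E)-1-(4-benzyloxy-5-bromo-2-hydroxyphenyl)-3-(4-methoxyphenyl)prop-2-en-1-one | COc1ccc(/C=C/C(=O)c2cc(Br)c(OCc3ccccc3)cc2O)cc1
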